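Moles per litre, not percent, is the unit to start from, since a percent of the starting material charged has a different base in larch (0.10 M), in elm (0.15 M) and in the new flasks (0.20 M).

| flask | starting material | partner | protic impurity | remark | time |
|---|---|---|---|---|---|
| larch | 0.10 M | 0.10 M | 0.10 M | run made earlier |  |
| elm | 0.15 M | 0.10 M | 0.10 M | run made earlier |  |
| west | 0.20 M | 0.100 M | 0.100 M |  | 6.0 min |
| south-west | 0.20 M | 0.100 M | 0.100 M |  | 5.0 min |
| north | 0.20 M | 0.100 M | 0.100 M |  | 4.0 min |

| run | time / min | target / % | starting material / % |
|---|---|---|---|
| larch | 0.333 | 8 | 96 |
| larch | 0.500 | 7 | 95 |
| larch | 0.667 | 4 | 92 |
| larch | 1.00 | 10 | 90 |
| larch | 1.50 | 19 | 74 |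
| larch | 2.50 | 36 | 61 |
| larch | 4.00 | 62 | 39 |
| elm | 0.200 | 0 | 96 |
| elm | 0.667 | 8 | 88 |
| elm | 1.00 | 16 | 83 |
| elm | 1.50 | 27 | 74 |
| elm | 2.50 | 46 | 55 |
| elm | 3.00 | 47 | 49 |
| elm | 4.00 | 56 | 44 |

(scatter of a reading: 2 percentage points)

- which of these there is most of at the end, counted by the starting material in it, west (target / starting material)
- which of these there is most of at the end, counted by the starting material in it, south-west (target / starting material)
- which of these there is most of at the end, counted by the starting material in it, north (target / starting material)
- the largest of these amounts at the end, in percent of the starting material charged, west
- the largest of these amounts at the end, in percent of the starting material charged, south-west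
- the largest of these amounts at the end, in percent of the starting material charged, north

- a reading or a percentage of target counts all its forms, free or not

What do the runs show? Target gained and starting material lost match within the scatter, so one starting material gives one target.

Your first answer for the new flasks? If one partner makes one target, target stops at 50.0% and 50.0% of the starting material stays.

Put that back against elm: does the partner deliver one for one? Elm's last reading, at 4.00 min, is 0.0840 M of target on 0.10 M of partner. Call target made per partner charged the partner yield, which reads 0.840 in elm. Elm is still moving but slowing, from 0.0285 M min⁻¹ to 0.0100 M min⁻¹, so that yield is a lower mark, and it carries the scatter.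

But north has a shorter time than the others: does it get that far? At 4.00 min larch holds 0.0620 M of target, less than elm, so more starting material gave more target in the same time. I therefore expect north to pass elm's figure by 4.0 min, and west and south-west with it.

Your reckoning, then? Starting material left is one minus the partner yield times partner over starting material. Elm's mark gives 58.0% and a yield of one gives 50.0%, so I commit to starting material as the largest amount, near 54.0% in each flask.

The forecast also names starting material (starting material, starting material, starting material) but stands lower than mine, at 51% for west, 52% for south-west and 53% for north, with “the partner nearly exhausted”.

The flasks give starting material at 54.7% in west, starting material at 54.8% in south-west and starting material at 55.2% in north, so the forecast held within its margin.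

    partner + protic impurity → quenched reagent (k = 0.0130 M⁻¹ s⁻¹)
    crystals ⇌ target, rate k2*(cs2 - [target]) while solid is left; crystals form when [target] > cs2 (solubility = 26.0 mM, k = 0.150 s⁻¹)
    starting material + partner → target + by-product (k = 0.0140 M⁻¹ s⁻¹)
    starting material + partner + by-product → target + 2 by-product (k = 2.10 M⁻² s⁻¹)

Put back, the partner yield is 0.906 in west and 0.897 in north. At the end of west, by-product stands at 0.0906 M against 0.00937 M of quenched reagent, ten times as much, and these are the partner's two rates summed over the run, with 0.060% of the partner left. The quenched reagent is worth 4.68% of the starting material, which is how far west stands above 50.0%.

In a neighbour flask, north with 0.34 M of starting material, north's yield gives 73.6% of starting material left. The computed flask holds 72.1%, with target at 27.9% and partner, the limiting reagent, at 0%.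

The data are simulated for substances that don't exist; the scatter is artificial.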